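**Retrosynthetic overview**
- The target is cut at the C1–aryl bond into guaiacol and the para-quinone methide of a 6-hydroxy-7-methoxytetralin whose two CH2OH groups are masked as benzyl ethers (removed last).
- That phenol comes from single O-methylation of the 6,7-catechol, which comes from oxidation of a 6,7-bis(boryl)tetralin.
- The bis(boryl)tetralin comes from a cobalt [2+2+2] cocyclisation of (4R,5R)-4,5-bis(benzyloxymethyl)octa-1,7-diyne with bis(pinacolboryl)acetylene. Carbocycle B closes first (C4a–C8a) and benzene ring A second (C5–C6, C7–C8), in the same step; the guaiacyl ring is bought.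
- The diyne comes from (1R,2R)-cyclohex-4-ene-1,2-dicarboxylic acid by reduction, benzylation, ozonolysis and twofold alkyne homologation, so the trans C2/C3 centres are bought.
- Feature: without the C1 aryl and the O-methyl, the tetralin core has a C2 axis through the midpoints of C2–C3, C4a–C8a and C6–C7 (exchanging C1/C4, C2/C3, C5/C8, C6/C7). Ring A therefore forms from symmetric partners with no regiochemistry, and the one O-methylation alone marks the benzylic carbon para to the free OH (C1, through C8a).

Key step: step 5

Remark: tetralin numbering of the target is used for all tetralin intermediates (C1 aryl-bearing, C2/C3 bearing CH2OR, C4 the CH2, OH on C6, OMe on C7); the resolved (1R,2R)-diacid and the diborylalkyne are taken as purchasable.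

**Step 1**
Reactants: 1 (1R,2R)-cyclohex-4-ene-1,2-dicarboxylic acid
Product: 2 [(1R,2R)-cyclohex-4-ene-1,2-diyl]dimethanol
Conditions: LiAlH4 (3 equiv), THF, 0 °C → reflux; then H2O/aq NaOH work-up
Reagents that add atoms: none
Why: Hydride reduction of both carboxylic acids by LiAlH4 gives the primary diol without touching the isolated alkene, and the two trans stereocentres are not epimerised under these conditions.

**Step 2**
Reactants: 2 [(1R,2R)-cyclohex-4-ene-1,2-diyl]dimethanol
Product: 3 (4R,5R)-4,5-bis(benzyloxymethyl)cyclohexene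
Conditions: NaH (2.5 equiv), BnBr (2.4 equiv), n-Bu4NI (cat.), THF/DMF, 0 °C → rt
Reagents that add atoms: benzyl bromide, BrCc1ccccc1
Why: Williamson etherification of the dialkoxide protects both primary alcohols as benzyl ethers, which should survive ozone at low temperature, basic methanol, hot cobalt catalysis, alkaline peroxide and Lewis acid and leave together in the last step.

**Step 3**
Reactants: 3 (4R,5R)-4,5-bis(benzyloxymethyl)cyclohexene
Product: 5 (3R,4R)-3,4-bis(benzyloxymethyl)hexanedial, via secondary ozonide 4 (not isolated)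
Conditions: O3, CH2Cl2, −78 °C (stopped at the first blue tint); then PPh3 (1.2 equiv), −78 °C → rt
Reagents that add atoms: ozone, [O-][O+]=O
Why: Ozonolysis with reductive work-up (1,3-dipolar cycloaddition, cycloreversion and recombination to the ozonide, then reduction by PPh3) cleaves the only alkene to the 1,6-dialdehyde, whose stereocentres are β to the carbonyls and cannot epimerise, while benzyl ethers tolerate a stoichiometric amount of ozone at −78 °C.

**Step 4**
Reactants: 5 (3R,4R)-3,4-bis(benzyloxymethyl)hexanedial; 6 dimethyl (1-diazo-2-oxopropyl)phosphonate (Ohira–Bestmann reagent)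
Product: 7 (4R,5R)-4,5-bis(benzyloxymethyl)octa-1,7-diyne
Conditions: 6 (2.6 equiv), K2CO3 (4 equiv), MeOH, 0 °C → rt; 5 added slowly to the pre-mixed reagent
Reagents that add atoms: dimethyl (1-diazo-2-oxopropyl)phosphonate (6), CC(=O)C(=[N+]=[N-])P(=O)(OC)OC
Why: Twofold Seyferth–Gilbert homologation in its Ohira–Bestmann form, in which methoxide deacetylates 6 to the diazomethylphosphonate anion that adds to each aldehyde, loses dimethyl phosphate and N2 and rearranges by 1,2-hydride shift of the alkylidene carbene, should give each terminal alkyne with one added carbon under conditions that leave the benzyl ethers and the stereocentres alone.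

**Step 5**
Reactants: 7 (4R,5R)-4,5-bis(benzyloxymethyl)octa-1,7-diyne; 8 bis(pinacolboryl)acetylene
Product: 9 (2R,3R)-2,3-bis(benzyloxymethyl)-6,7-bis(pinacolboryl)-1,2,3,4-tetrahydronaphthalene
Conditions: CpCo(CO)2 (monovalent cobalt, 20 mol %), 8 (3 equiv), o-xylene, reflux, hν (tungsten lamp), argon; 7 added by syringe pump over 10 h
Reagents that add atoms: bis(pinacolboryl)acetylene (8), CC1(C)OB(C#CB2OC(C)(C)C(C)(C)O2)OC1(C)C
Why: Loss of CO from CpCo(CO)2 gives a CpCo fragment of monovalent cobalt that binds both alkynes of 7 and couples them oxidatively to a bicyclic cobaltacyclopentadiene of trivalent cobalt, which forms C4a–C8a and closes ring B as a six-membered carbocycle across the four-carbon sp3 tether; coordination and insertion of 8 (or its [4+2] addition across the metallacycle) and reductive elimination then form C5–C6 and C7–C8, close benzene ring A and release CpCo. The closest known reaction type is the CpCo(CO)2-mediated [2+2+2] cocyclisation of 1,7-diynes with bis(trimethylsilyl)acetylene or alkynylboronates to 6,7-disubstituted tetralins. No stereocentre is formed, and the bought centres C2 and C3 are remote from the reacting carbons and untouched. The only selectivity needed is chemoselectivity for cross-cyclisation over diyne oligomerisation, secured by an excess of the hindered diborylalkyne 8, which is slow to self-trimerise, and by slow addition of 7. The C2 axis of 7 makes its two alkynes equivalent and 8 is symmetric, so no regioisomer can arise.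

**Step 6**
Reactants: 9 (2R,3R)-2,3-bis(benzyloxymethyl)-6,7-bis(pinacolboryl)-1,2,3,4-tetrahydronaphthalene
Product: 10 (2R,3R)-2,3-bis(benzyloxymethyl)-1,2,3,4-tetrahydronaphthalene-6,7-diol
Conditions: 30% aq H2O2, NaOH (2.2 equiv), THF, 0 °C, argon; then aq NH4Cl/Na2S2O3
Reagents that add atoms: hydrogen peroxide, OO
Why: Oxidative ipso-hydroxylation of arylboronates (hydroperoxide adds to boron, the aryl group migrates from boron to oxygen, and the borate ester hydrolyses) should convert both C–B bonds to C–OH and give the C2-symmetric catechol, which is kept under argon and worked up cold to avoid quinone formation.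

**Step 7**
Reactants: 10 (2R,3R)-2,3-bis(benzyloxymethyl)-1,2,3,4-tetrahydronaphthalene-6,7-diol
Product: 11 (2R,3R)-2,3-bis(benzyloxymethyl)-7-methoxy-1,2,3,4-tetrahydronaphthalen-6-ol
Conditions: MeI (1.05 equiv), Li2CO3 (1.2 equiv), DMF, 50 °C, argon
Reagents that add atoms: iodomethane, CI
Why: Williamson O-methylation with one equivalent of MeI and the weak base Li2CO3 should stop largely at the monoether because only the first, more acidic catechol hydroxyl is deprotonated, and since the C2 axis exchanges the two hydroxyls either one gives the same compound, in which the benzylic carbon para to the remaining OH (through C8a) is now C1.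

**Step 8**
Reactants: 11 (2R,3R)-2,3-bis(benzyloxymethyl)-7-methoxy-1,2,3,4-tetrahydronaphthalen-6-ol; 12 guaiacol (2-methoxyphenol)
Product: 14 (1S,2R,3R)-2,3-bis(benzyloxymethyl)-1-(4-hydroxy-3-methoxyphenyl)-7-methoxy-1,2,3,4-tetrahydronaphthalen-6-ol, via quinone methide 13 (not isolated)
Conditions: Ag2O (3 equiv), CH2Cl2 (0.02 M), rt, dark, argon; filtered through Celite into 12 (10 equiv), BF3·OEt2 (0.3 equiv), CH2Cl2, −78 → −40 °C
Reagents that add atoms: guaiacol (12), COc1ccccc1O
Why: Ag2O dehydrogenates the para-alkylphenol to the para-quinone methide (C6=O, C8a=C1; C4 is para to OMe and cannot be engaged), and BF3-activated 1,6-addition of guaiacol through its carbon para to OH (Friedel–Crafts alkylation by a quinone methide, para to the stronger donor and least hindered) should set C1 by attack on the face opposite the adjacent C2 benzyloxymethyl group, giving the 1,2-trans, all-equatorial (1S) isomer, which is also the thermodynamically preferred one.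

**Step 9**
Reactants: 14 (1S,2R,3R)-2,3-bis(benzyloxymethyl)-1-(4-hydroxy-3-methoxyphenyl)-7-methoxy-1,2,3,4-tetrahydronaphthalen-6-ol
Product: 15 (1S,2R,3R)-1-(4-hydroxy-3-methoxyphenyl)-2,3-bis(hydroxymethyl)-7-methoxy-1,2,3,4-tetrahydronaphthalen-6-ol (target)
Conditions: H2 (1 atm), 10% Pd/C, EtOAc/MeOH, rt
Reagents that add atoms: none
Why: Catalytic hydrogenolysis over Pd/C cleaves the two alkyl benzyl ethers to the primary alcohols and toluene, while the phenols, the aryl methyl ethers and the doubly benzylic C1 position are inert at ambient pressure and temperature, so no stereocentre is touched.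

**Compound list**
1 | (1R,2R)-cyclohex-4-ene-1,2-dicarboxylic acid | OC(=O)[C@@H]1CC=CC[C@H]1C(=O)O | starting material
2 | [(1R,2R)-cyclohex-4-ene-1,2-diyl]dimethanol | OC[C@@H]1CC=CC[C@H]1CO | intermediate
3 | (4R,5R)-4,5-bis(benzyloxymethyl)cyclohexene | C(OCc1ccccc1)[C@@H]1CC=CC[C@H]1COCc1ccccc1 | intermediate
4 | (3R,4R)-3,4-bis(benzyloxymethyl)-7,8,9-trioxabicyclo[4.2.1]nonane (secondary ozonide; bridgeheads cis by constraint, one diastereomer possible) | C1(O2)C[C@@H](COCc3ccccc3)[C@H](COCc3ccccc3)CC2OO1 | intermediate (not isolated)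
5 | (3R,4R)-3,4-bis(benzyloxymethyl)hexanedial | O=CC[C@@H](COCc1ccccc1)[C@H](COCc1ccccc1)CC=O | intermediate
6 | dimethyl (1-diazo-2-oxopropyl)phosphonate | CC(=O)C(=[N+]=[N-])P(=O)(OC)OC | starting material
7 | (4R,5R)-4,5-bis(benzyloxymethyl)octa-1,7-diyne | C#CC[C@@H](COCc1ccccc1)[C@H](COCc1ccccc1)CC#C | intermediate
8 | bis(pinacolboryl)acetylene | CC1(C)OB(C#CB2OC(C)(C)C(C)(C)O2)OC1(C)C | starting material
9 | (2R,3R)-2,3-bis(benzyloxymethyl)-6,7-bis(pinacolboryl)-1,2,3,4-tetrahydronaphthalene | C1c2cc(B3OC(C)(C)C(C)(C)O3)c(B3OC(C)(C)C(C)(C)O3)cc2C[C@@H](COCc2ccccc2)[C@@H]1COCc1ccccc1 | intermediate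
10 | (2R,3R)-2,3-bis(benzyloxymethyl)-1,2,3,4-tetrahydronaphthalene-6,7-diol | C1c2cc(O)c(O)cc2C[C@@H](COCc2ccccc2)[C@@H]1COCc1ccccc1 | intermediate
11 | (2R,3R)-2,3-bis(benzyloxymethyl)-7-methoxy-1,2,3,4-tetrahydronaphthalen-6-ol | C1c2cc(OC)c(O)cc2C[C@@H](COCc2ccccc2)[C@@H]1COCc1ccccc1 | intermediate
12 | guaiacol (2-methoxyphenol) | COc1ccccc1O | starting material
13 | (6R,7R)-6,7-bis(benzyloxymethyl)-3-methoxy-7,8-dihydro-6H-naphthalen-2-one (para-quinone methide; tetralin numbering C6=O, C1=C8a) | O=C1C=C2C[C@@H](COCc3ccccc3)[C@H](COCc3ccccc3)C=C2C=C1OC | intermediate (not isolated)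
14 | (1S,2R,3R)-2,3-bis(benzyloxymethyl)-1-(4-hydroxy-3-methoxyphenyl)-7-methoxy-1,2,3,4-tetrahydronaphthalen-6-ol | COc1cc([C@H]2c3cc(OC)c(O)cc3C[C@@H](COCc3ccccc3)[C@@H]2COCc2ccccc2)ccc1O | intermediate
15 | (1S,2R,3R)-1-(4-hydroxy-3-methoxyphenyl)-2,3-bis(hydroxymethyl)-7-methoxy-1,2,3,4-tetrahydronaphthalen-6-ol | COc1cc([C@H]2c3cc(OC)c(O)cc3C[C@@H](CO)[C@@H]2CO)ccc1O | target

Total step count: 9
Longest linear sequence: 9 steps (1 → 15)

**Steps most likely to fail**

Step 8. The quinone methide may tautomerise to the 1,2-dihydronaphthalene (which would erase C2) or dimerise before it is trapped. Guaiacol may also be attacked para to its methoxy group, ortho to its hydroxyl or at oxygen, and the facial preference at C1 may be incomplete. The fallback replaces the Friedel–Crafts step by conjugate addition of a regiodefined aryl organometallic. It sets out from 11: the quinone methide 13 is generated with Ag2O and filtered as before, then added at −78 °C in THF to (4-benzyloxy-3-methoxyphenyl)magnesium bromide F1 (from purchased 1-benzyloxy-4-bromo-2-methoxybenzene and Mg, 3 equiv) with CuBr·SMe2 (10 mol %). 1,6-Addition anti to the C2 substituent, followed by aqueous NH4Cl, should give (1S,2R,3R)-1-(4-benzyloxy-3-methoxyphenyl)-2,3-bis(benzyloxymethyl)-7-methoxy-1,2,3,4-tetrahydronaphthalen-6-ol F2. Hydrogenolysis of its three benzyl ethers under the conditions of step 9 comes back to the route at the target 15.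

Step 5. The terminal diyne may oligomerise with itself, the bulky diborylalkyne may insert too slowly into the cobaltacycle, or the crowded vicinal diboronate may lose boron on isolation. The fallback sets out from 7, which is cocyclised with purchased bis(trimethylsilyl)acetylene as solvent (CpCo(CO)2, reflux, hν) to (2R,3R)-2,3-bis(benzyloxymethyl)-6,7-bis(trimethylsilyl)-1,2,3,4-tetrahydronaphthalene F3. Ipso-iododesilylation with ICl (2.2 equiv, CH2Cl2, 0 °C) should give (2R,3R)-2,3-bis(benzyloxymethyl)-6,7-diiodo-1,2,3,4-tetrahydronaphthalene F4. Ullmann-type methoxylation (CuI, NaOMe, MeOH/DMF, 100 °C) then gives (2R,3R)-2,3-bis(benzyloxymethyl)-6,7-dimethoxy-1,2,3,4-tetrahydronaphthalene F5. NaSEt in DMF at 110 °C should remove one methyl group only, because the phenoxide formed deactivates the neighbouring methyl ether. The two methoxy groups are symmetry-equivalent, so this comes back to the route at 11, bypassing 9 and 10.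

Step 4. Base-induced intramolecular aldol condensation of the 1,6-dialdehyde to a cyclopentene carbaldehyde may compete with the homologation in K2CO3/MeOH, or only one aldehyde may be converted. The fallback is a Corey–Fuchs sequence that avoids the basic step on the dialdehyde. It sets out from 5, which with CBr4/PPh3 in CH2Cl2 at 0 °C should give (4R,5R)-4,5-bis(benzyloxymethyl)-1,1,8,8-tetrabromoocta-1,7-diene F6. n-BuLi (4.4 equiv, THF, −78 °C) then converts both ends by elimination and lithium–bromine exchange into the acetylides, and protonation with aqueous NH4Cl comes back to the route at the diyne 7.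

**Further compounds**
F1 | step 8 | (4-benzyloxy-3-methoxyphenyl)magnesium bromide | COc1cc([Mg]Br)ccc1OCc1ccccc1
F2 | step 8 | (1S,2R,3R)-1-(4-benzyloxy-3-methoxyphenyl)-2,3-bis(benzyloxymethyl)-7-methoxy-1,2,3,4-tetrahydronaphthalen-6-ol | COc1cc([C@H]2c3cc(OC)c(O)cc3C[C@@H](COCc3ccccc3)[C@@H]2COCc2ccccc2)ccc1OCc1ccccc1
F3 | step 5 | (2R,3R)-2,3-bis(benzyloxymethyl)-6,7-bis(trimethylsilyl)-1,2,3,4-tetrahydronaphthalene | C1c2cc([Si](C)(C)C)c([Si](C)(C)C)cc2C[C@@H](COCc2ccccc2)[C@@H]1COCc1ccccc1
F4 | step 5 | (2R,3R)-2,3-bis(benzyloxymethyl)-6,7-diiodo-1,2,3,4-tetrahydronaphthalene | C1c2cc(I)c(I)cc2C[C@@H](COCc2ccccc2)[C@@H]1COCc1ccccc1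
F5 | step 5 | (2R,3R)-2,3-bis(benzyloxymethyl)-6,7-dimethoxy-1,2,3,4-tetrahydronaphthalene | C1c2cc(OC)c(OC)cc2C[C@@H](COCc2ccccc2)[C@@H]1COCc1ccccc1
F6 | step 4 | (4R,5R)-4,5-bis(benzyloxymethyl)-1,1,8,8-tetrabromoocta-1,7-diene | BrC(Br)=CC[C@@H](COCc1ccccc1)[C@H](COCc1ccccc1)CC=C(Br)Br
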